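The (1S,2S) arm of the target (C1 carbinol on outer ring A, C2 on inner ring B, C3 hydroxymethyl) becomes a trans-4,5-diaryl-1,3-dioxane once a CH2O unit bridges its two hydroxyls, and that ring is the sum of an (E)-stilbene and two formaldehyde molecules. A chiral confined Brønsted acid adds both across the alkene in one operation: the C2–C3 and C1–O bonds form, the dioxane closes, both stereocentres are set and the 1,3-diol emerges protected. The precursor is the (E)-stilbene with para-benzyloxy ring A and an electron-poor ring B (ortho acetoxy, bromine as later benzylic handle). The mirror-image dioxane, inverted at C1, supplies the (1S,2R) arm; lactone enolate alkylation joins the halves.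

Key step: step 3

Remark on the chemistry: which hand of the confined acid gives the (4S,5S)-dioxane cannot be predicted for this substrate; the IDPi enantiomers to be taken in steps 3 and 4 are fixed on the first run by X-ray analysis of the bromine-containing product.

Abbreviations: Ar = 4-(benzyloxy)-3-methoxyphenyl (outer ring A, protected); TBS = tert-butyldimethylsilyl; IDPi = confined imidodiphosphorimidate Brønsted acid. The target is the (3S,4S)-trans-lactone; the arm on the C4 benzyl group is (1S,2S), the arm on the C3 benzyl group is (1S,2R).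

Step 1
Reactants: 1 [4-(benzyloxy)-3-methoxyphenyl]methanol
Product: 2 diethyl {[4-(benzyloxy)-3-methoxyphenyl]methyl}phosphonate
Conditions: P(OEt)3 (1.5 equiv), ZnI2 (1.5 equiv), toluene, reflux
Reagents that add atoms: triethyl phosphite, CCOP(OCC)OCC
Why: The zinc iodide-mediated Michaelis–Arbuzov-type phosphonylation turns electron-rich benzylic alcohols directly into diethyl benzylphosphonates, the para-alkoxy group easing ionisation of the activated alcohol.

Step 2
Reactants: 2 diethyl {[4-(benzyloxy)-3-methoxyphenyl]methyl}phosphonate; 3 5-bromo-2-hydroxy-3-methoxybenzaldehyde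
Product: 5 2-{(E)-2-[4-(benzyloxy)-3-methoxyphenyl]ethenyl}-4-bromo-6-methoxyphenyl acetate, via potassium phenoxide 4 (not isolated)
Conditions: KOtBu (2.5 equiv), THF–DMF, 0 °C → rt; then Ac2O (2 equiv), 0 °C
Reagents that add atoms: acetic anhydride, CC(=O)OC(C)=O
Why: Horner–Wadsworth–Emmons olefination of the aldehyde (reacting as its phenoxide, hence the extra base) with the benzylic phosphonate anion should give the E alkene through reversible addition and elimination from the more stable adduct, and the stilbene phenoxide is acetylated in the same flask.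

Step 3
Reactants: 5 2-{(E)-2-[4-(benzyloxy)-3-methoxyphenyl]ethenyl}-4-bromo-6-methoxyphenyl acetate; 6 formaldehyde (two units, supplied as paraformaldehyde)
Product: 7 2-{(4S,5S)-4-[4-(benzyloxy)-3-methoxyphenyl]-1,3-dioxan-5-yl}-4-bromo-6-methoxyphenyl acetate (trans)
Conditions: (CH2O)n (6 equiv of CH2O), IDPi (5 mol %) of the hand that delivers the (4S,5S)-dioxane, CHCl3, 0 °C → rt
Reagents that add atoms: none
Why: Proposed new method: inside the chiral anion pocket the acid activates formaldehyde (or its hemiacetal dimer), the alkene carbon next to ring B attacks it to make the C5–C6 bond (arm C2–C3) while positive charge builds on the carbon next to ring A, and the oxygen of the second formaldehyde unit then makes the C4–O3 bond (arm C1–O), a formal [2+2+2] union. The closest known reaction type is the confined-acid-catalysed asymmetric Prins reaction of styrenes with paraformaldehyde to 4-aryl-1,3-dioxanes, in which a 1,2-diaryl alkene has not been used. The one ring closes as a six-membered 1,3-dioxane by capture of the benzylic cation (or its concerted, asynchronous equivalent) by the hemiacetal oxygen. C5 is set by the catalyst, which selects the alkene face for C–C bond formation, and C4 follows as trans through suprafacial addition across the E alkene and, should the benzylic C–O bond reopen, through the diequatorial preference, so its sense is tied to C5. The step needs regioselectivity (carbon to the ring-B side, oxygen to the ring-A side): the para-benzyloxy group stabilises charge next to ring A, whereas ring B with its twisted ortho-acetoxy group and meta bromine and methoxy groups cannot compete, and the acetate also stops the phenol oxygen from trapping the cation as a dihydrobenzofuran.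

Step 4
Reactants: 5 2-{(E)-2-[4-(benzyloxy)-3-methoxyphenyl]ethenyl}-4-bromo-6-methoxyphenyl acetate; 6 formaldehyde (two units, supplied as paraformaldehyde)
Product: 8 2-{(4R,5R)-4-[4-(benzyloxy)-3-methoxyphenyl]-1,3-dioxan-5-yl}-4-bromo-6-methoxyphenyl acetate (trans)
Conditions: (CH2O)n (6 equiv of CH2O), IDPi (5 mol %) of the hand that delivers the (4R,5R)-dioxane, CHCl3, 0 °C → rt
Reagents that add atoms: none
Why: Proposed new method: the mirror-image acid runs the same asynchronous Prins addition of two formaldehyde units across the stilbene (C–C bond at the ring-B carbon, C–O bond at the ring-A carbon, six-membered closure) and so sets C5 by catalyst control and C4 as trans in the opposite absolute sense; the closest known reaction type is the confined-acid-catalysed Prins dioxane synthesis from styrenes and paraformaldehyde.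

Step 5
Reactants: 7 2-{(4S,5S)-4-Ar-1,3-dioxan-5-yl}-4-bromo-6-methoxyphenyl acetate
Product: 10 (4S,5S)-4-[4-(benzyloxy)-3-methoxyphenyl]-5-[2-(benzyloxy)-5-bromo-3-methoxyphenyl]-1,3-dioxane, via phenol 9 (not isolated)
Conditions: K2CO3 (3 equiv), MeOH–DMF, rt; then BnBr (2 equiv), 50 °C
Reagents that add atoms: benzyl bromide, BrCc1ccccc1
Why: Base-catalysed methanolysis of the aryl acetate followed by Williamson benzylation of the phenoxide exchanges the electron-poor mask for a group that survives organolithium chemistry and is removed last by hydrogenolysis, the dioxane and the aryl bromide being inert to carbonate.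

Step 6
Reactants: 10 (4S,5S)-4-Ar-5-[2-(benzyloxy)-5-bromo-3-methoxyphenyl]-1,3-dioxane
Product: 12 4-(benzyloxy)-3-{(4S,5S)-4-[4-(benzyloxy)-3-methoxyphenyl]-1,3-dioxan-5-yl}-5-methoxybenzaldehyde, via aryllithium 11 (not isolated)
Conditions: n-BuLi (1.1 equiv), THF, −78 °C; DMF (3 equiv), −78 → 0 °C; H2O
Reagents that add atoms: N,N-dimethylformamide, CN(C)C=O
Why: Bromine–lithium exchange is faster at −78 °C than any deprotonation of the benzyl ethers or the acetal, and the aryllithium is formylated by DMF (Bouveault aldehyde synthesis).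

Step 7
Reactants: 12 4-(benzyloxy)-3-{(4S,5S)-4-Ar-1,3-dioxan-5-yl}-5-methoxybenzaldehyde; 13 dimethyl succinate
Product: 14 (3E)-4-{4-(benzyloxy)-3-[(4S,5S)-4-Ar-1,3-dioxan-5-yl]-5-methoxyphenyl}-3-(methoxycarbonyl)but-3-enoic acid
Conditions: NaOMe (3 equiv), MeOH, reflux; then 1 M HCl to pH 3, 0 °C
Reagents that add atoms: none
Why: Stobbe condensation: aldol addition, lactonisation to the paraconate and eliminative ring opening give the arylidene succinic half-ester, mainly as the E isomer, and the methylene acetal tolerates the brief cold acidification.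

Step 8
Reactants: 14 (3E)-4-aryl-3-(methoxycarbonyl)but-3-enoic acid
Product: 15 (3S)-4-{4-(benzyloxy)-3-[(4S,5S)-4-Ar-1,3-dioxan-5-yl]-5-methoxyphenyl}-3-(methoxycarbonyl)butanoic acid
Conditions: H2 (6 bar), [Rh(cod)((R,R)-Et-DuPhos)]BF4 (1 mol %), NaOMe (10 mol %), MeOH, rt
Reagents that add atoms: none
Why: Rhodium–bisphospholane asymmetric hydrogenation of a Stobbe itaconate half-ester: carboxylate and alkene chelate the metal, the ligand fixes the face of hydrogen delivery and sets C3 as S (ligand hand to be confirmed on the first run, the antipode being used otherwise), and benzyl ethers and the dioxane are inert to this homogeneous catalyst.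

Step 9
Reactants: 15 (3S)-4-aryl-3-(methoxycarbonyl)butanoic acid
Product: 17 (4S)-4-{4-(benzyloxy)-3-[(4S,5S)-4-Ar-1,3-dioxan-5-yl]-5-methoxybenzyl}dihydrofuran-2(3H)-one, via hydroxy acid 16 (not isolated)
Conditions: KOH (1.0 equiv), EtOH; CaCl2, NaBH4, −10 °C → rt; then 2 M HCl, rt
Reagents that add atoms: none
Why: Calcium borohydride reduces the methyl ester but not the carboxylate salt, and acidification closes the five-membered ring by lactonisation of the gamma-hydroxy acid without touching the stereocentre.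

Step 10
Reactants: 8 2-{(4R,5R)-4-Ar-1,3-dioxan-5-yl}-4-bromo-6-methoxyphenyl acetate
Product: 19 (4R,5R)-4-[4-(benzyloxy)-3-methoxyphenyl]-5-[2-(benzyloxy)-5-bromo-3-methoxyphenyl]-1,3-dioxane, via phenol 18 (not isolated)
Conditions: K2CO3 (3 equiv), MeOH–DMF, rt; then BnBr (2 equiv), 50 °C
Reagents that add atoms: benzyl bromide, BrCc1ccccc1
Why: The same methanolysis and Williamson benzylation as in step 5, applied to the enantiomeric series.

Step 11
Reactants: 19 (4R,5R)-4-Ar-5-[2-(benzyloxy)-5-bromo-3-methoxyphenyl]-1,3-dioxane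
Product: 21 (1R,2R)-1-[4-(benzyloxy)-3-methoxyphenyl]-2-[2-(benzyloxy)-5-bromo-3-methoxyphenyl]propane-1,3-diol, via bipyridinium salt 20 (not isolated)
Conditions: TMSOTf (3 equiv), 2,2′-bipyridyl (4 equiv), CH2Cl2, 0 °C → rt; then H2O, rt
Reagents that add atoms: none
Why: Silyl triflate–2,2′-bipyridyl cleavage of a methylene acetal: the less hindered oxygen is silylated, the oxocarbenium ion is trapped as an N-(alkoxymethyl)bipyridinium salt and water releases formaldehyde, so only the O–CH2–O carbon reacts and C1 and C2 keep their configuration.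

Step 12
Reactants: 21 (1R,2R)-1-Ar-2-[2-(benzyloxy)-5-bromo-3-methoxyphenyl]propane-1,3-diol
Product: 22 (1R,2R)-1-[4-(benzyloxy)-3-methoxyphenyl]-2-[2-(benzyloxy)-5-bromo-3-methoxyphenyl]-3-[(tert-butyldimethylsilyl)oxy]propan-1-ol
Conditions: TBSCl (1.05 equiv), imidazole (2 equiv), CH2Cl2, 0 °C
Reagents that add atoms: tert-butyldimethylsilyl chloride, CC(C)(C)[Si](C)(C)Cl
Why: Silylation with the bulky chlorosilane is selective for the primary hydroxyl over the hindered secondary benzylic one.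

Step 13
Reactants: 22 (1R,2R)-1-Ar-2-[2-(benzyloxy)-5-bromo-3-methoxyphenyl]-3-(TBS-oxy)propan-1-ol
Product: 24 (1S,2R)-1-[4-(benzyloxy)-3-methoxyphenyl]-2-[2-(benzyloxy)-5-bromo-3-methoxyphenyl]-3-[(tert-butyldimethylsilyl)oxy]propan-1-ol, via 4-nitrobenzoate 23 (not isolated)
Conditions: 4-O2NC6H4CO2H (3 equiv), PPh3 (3 equiv), DIAD (3 equiv), toluene, −20 °C → rt; then K2CO3, MeOH, rt
Reagents that add atoms: 4-nitrobenzoic acid, OC(=O)c1ccc(cc1)[N+](=O)[O-] (its oxygen becomes the C1 hydroxyl oxygen)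
Why: Mitsunobu reaction: 4-nitrobenzoate displaces the alkoxyphosphonium group at C1 by SN2 with inversion (1R to 1S), the non-polar solvent, low temperature and acidic pronucleophile disfavouring ionisation of the electron-rich benzylic centre, and methanolysis then cleaves the ester at the acyl carbon so the new configuration is kept.

Step 14
Reactants: 24 (1S,2R)-1-Ar-2-[2-(benzyloxy)-5-bromo-3-methoxyphenyl]-3-(TBS-oxy)propan-1-ol
Product: 25 (1S,2R)-1-[4-(benzyloxy)-3-methoxyphenyl]-2-[2-(benzyloxy)-5-bromo-3-methoxyphenyl]propane-1,3-diol bis(tert-butyldimethylsilyl) ether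
Conditions: TBSOTf (1.5 equiv), 2,6-lutidine (3 equiv), CH2Cl2, 0 °C
Reagents that add atoms: tert-butyldimethylsilyl triflate, CC(C)(C)[Si](C)(C)OS(=O)(=O)C(F)(F)F
Why: The silyl triflate silylates the hindered secondary benzylic alcohol under buffered conditions that do not ionise the C1–O bond.

Step 15
Reactants: 25 bis(TBS) ether of the (1S,2R)-bromo diol
Product: 28 {4-(benzyloxy)-3-[(1S,2R)-1-Ar-1,3-bis(TBS-oxy)propan-2-yl]-5-methoxyphenyl}methanol, via aryllithium 26 (not isolated), via aldehyde 27 (not isolated)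
Conditions: n-BuLi (1.1 equiv), THF, −78 °C; DMF (3 equiv), −78 → 0 °C; then MeOH, NaBH4, 0 °C
Reagents that add atoms: N,N-dimethylformamide, CN(C)C=O
Why: Bromine–lithium exchange and formylation as in step 6, with borohydride reduction of the aldehyde in the same flask; silyl and benzyl ethers tolerate all three operations.

Step 16
Reactants: 28 {4-(benzyloxy)-3-[(1S,2R)-1-Ar-1,3-bis(TBS-oxy)propan-2-yl]-5-methoxyphenyl}methanol
Product: 29 4-(benzyloxy)-3-[(1S,2R)-1-Ar-1,3-bis(TBS-oxy)propan-2-yl]-5-methoxybenzyl bromide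
Conditions: CBr4 (1.3 equiv), PPh3 (1.3 equiv), CH2Cl2, 0 °C; used at once
Reagents that add atoms: carbon tetrabromide, BrC(Br)(Br)Br
Why: The Appel reaction converts the primary benzylic alcohol into the bromide under neutral conditions that leave the silyl ethers intact.

Step 17
Reactants: 17 (4S)-4-{4-(benzyloxy)-3-[(4S,5S)-4-Ar-1,3-dioxan-5-yl]-5-methoxybenzyl}dihydrofuran-2(3H)-one; 29 4-(benzyloxy)-3-[(1S,2R)-1-Ar-1,3-bis(TBS-oxy)propan-2-yl]-5-methoxybenzyl bromide
Product: 31 (3S,4S)-3-{4-(benzyloxy)-3-[(1S,2R)-1-Ar-1,3-bis(TBS-oxy)propan-2-yl]-5-methoxybenzyl}-4-{4-(benzyloxy)-3-[(4S,5S)-4-Ar-1,3-dioxan-5-yl]-5-methoxybenzyl}dihydrofuran-2(3H)-one, via lithium enolate 30 (not isolated)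
Conditions: LiHMDS (1.1 equiv), THF, −78 °C; then 29, HMPA (2 equiv), −78 → −40 °C
Reagents that add atoms: none
Why: Alkylation of the lactone lithium enolate with the benzylic bromide takes place on the face anti to the C4 substituent, which sets C3 as S and gives the 3,4-trans lactone (substrate-controlled enolate alkylation).

Step 18
Reactants: 31 (3S,4S)-lactone with the dioxane on the C4 benzyl ring and the bis(TBS) arm on the C3 benzyl ring
Product: 33 (3S,4S)-3-{4-(benzyloxy)-3-[(1S,2R)-1-Ar-1,3-bis(TBS-oxy)propan-2-yl]-5-methoxybenzyl}-4-{4-(benzyloxy)-3-[(1S,2S)-1-Ar-1,3-dihydroxypropan-2-yl]-5-methoxybenzyl}dihydrofuran-2(3H)-one, via bipyridinium salt 32 (not isolated)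
Conditions: TMSOTf (3 equiv), 2,2′-bipyridyl (4 equiv), CH2Cl2, 0 °C → rt; then H2O, rt
Reagents that add atoms: none
Why: The same silyl triflate–2,2′-bipyridyl methylene acetal cleavage as in step 11 frees the (1S,2S) diol with retention, the bipyridyl buffering the medium so that lactone, benzyl ethers and TBS ethers persist.

Step 19
Reactants: 33 (3S,4S)-lactone with free (1S,2S) diol and bis(TBS) (1S,2R) arm
Product: 34 (3S,4S)-3-{4-(benzyloxy)-3-[(1S,2R)-1-Ar-1,3-dihydroxypropan-2-yl]-5-methoxybenzyl}-4-{4-(benzyloxy)-3-[(1S,2S)-1-Ar-1,3-dihydroxypropan-2-yl]-5-methoxybenzyl}dihydrofuran-2(3H)-one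
Conditions: TBAF (3 equiv), AcOH (3 equiv), THF, 0 °C → rt
Reagents that add atoms: none
Why: Fluoride cleaves both silyl ethers, and buffering with acetic acid keeps the medium too weakly basic to open the lactone.

Step 20
Reactants: 34 tetra-O-benzyl ether of the target
Product: 35 CNP0113972.1, (3S,4S)-3-{3-[(1S,2R)-1,3-dihydroxy-1-(4-hydroxy-3-methoxyphenyl)propan-2-yl]-4-hydroxy-5-methoxybenzyl}-4-{3-[(1S,2S)-1,3-dihydroxy-1-(4-hydroxy-3-methoxyphenyl)propan-2-yl]-4-hydroxy-5-methoxybenzyl}dihydrofuran-2(3H)-one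
Conditions: H2 (1 atm), Pd/C (10 %), EtOAc–MeOH, rt, stopped at full conversion
Reagents that add atoms: none
Why: Hydrogenolysis of the four aryl benzyl ethers over palladium on carbon under neutral conditions is faster than cleavage of the secondary benzylic C–OH bonds and avoids the acid or base that would cause quinone methide formation or closure to a dihydrobenzofuran.

Compound list
1 | [4-(benzyloxy)-3-methoxyphenyl]methanol | COc1cc(CO)ccc1OCc1ccccc1 | starting material
2 | diethyl {[4-(benzyloxy)-3-methoxyphenyl]methyl}phosphonate | CCOP(=O)(Cc1ccc(OCc2ccccc2)c(OC)c1)OCC | intermediate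
3 | 5-bromo-2-hydroxy-3-methoxybenzaldehyde | COc1cc(Br)cc(C=O)c1O | starting material
4 | potassium 2-{(E)-2-[4-(benzyloxy)-3-methoxyphenyl]ethenyl}-4-bromo-6-methoxyphenoxide | [K+].COc1cc(/C=C/c2cc(Br)cc(OC)c2[O-])ccc1OCc1ccccc1 | intermediate (not isolated)
5 | 2-{(E)-2-[4-(benzyloxy)-3-methoxyphenyl]ethenyl}-4-bromo-6-methoxyphenyl acetate | COc1cc(/C=C/c2cc(Br)cc(OC)c2OC(C)=O)ccc1OCc1ccccc1 | intermediate
6 | formaldehyde (supplied as paraformaldehyde) | C=O | starting material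
7 | 2-{(4S,5S)-4-[4-(benzyloxy)-3-methoxyphenyl]-1,3-dioxan-5-yl}-4-bromo-6-methoxyphenyl acetate | COc1cc([C@@H](OCOC5)[C@H]5c2cc(Br)cc(OC)c2OC(C)=O)ccc1OCc1ccccc1 | intermediate
8 | 2-{(4R,5R)-4-[4-(benzyloxy)-3-methoxyphenyl]-1,3-dioxan-5-yl}-4-bromo-6-methoxyphenyl acetate | COc1cc([C@H](OCOC5)[C@@H]5c2cc(Br)cc(OC)c2OC(C)=O)ccc1OCc1ccccc1 | intermediate
9 | 2-{(4S,5S)-4-[4-(benzyloxy)-3-methoxyphenyl]-1,3-dioxan-5-yl}-4-bromo-6-methoxyphenol | COc1cc([C@@H](OCOC5)[C@H]5c2cc(Br)cc(OC)c2O)ccc1OCc1ccccc1 | intermediate (not isolated)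
10 | (4S,5S)-4-[4-(benzyloxy)-3-methoxyphenyl]-5-[2-(benzyloxy)-5-bromo-3-methoxyphenyl]-1,3-dioxane | COc1cc([C@@H](OCOC5)[C@H]5c2cc(Br)cc(OC)c2OCc2ccccc2)ccc1OCc1ccccc1 | intermediate
11 | aryllithium from 10 (lithium in place of bromine) | COc1cc([C@@H](OCOC5)[C@H]5c2cc([Li])cc(OC)c2OCc2ccccc2)ccc1OCc1ccccc1 | intermediate (not isolated)
12 | 4-(benzyloxy)-3-{(4S,5S)-4-[4-(benzyloxy)-3-methoxyphenyl]-1,3-dioxan-5-yl}-5-methoxybenzaldehyde | COc1cc([C@@H](OCOC5)[C@H]5c2cc(C=O)cc(OC)c2OCc2ccccc2)ccc1OCc1ccccc1 | intermediate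
13 | dimethyl succinate | COC(=O)CCC(=O)OC | starting material
14 | (3E)-4-{4-(benzyloxy)-3-[(4S,5S)-4-Ar-1,3-dioxan-5-yl]-5-methoxyphenyl}-3-(methoxycarbonyl)but-3-enoic acid | COc1cc([C@@H](OCOC5)[C@H]5c2cc(/C=C(\CC(=O)O)C(=O)OC)cc(OC)c2OCc2ccccc2)ccc1OCc1ccccc1 | intermediate
15 | (3S)-4-{4-(benzyloxy)-3-[(4S,5S)-4-Ar-1,3-dioxan-5-yl]-5-methoxyphenyl}-3-(methoxycarbonyl)butanoic acid | COc1cc([C@@H](OCOC5)[C@H]5c2cc(C[C@@H](CC(=O)O)C(=O)OC)cc(OC)c2OCc2ccccc2)ccc1OCc1ccccc1 | intermediate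
16 | (3S)-4-{4-(benzyloxy)-3-[(4S,5S)-4-Ar-1,3-dioxan-5-yl]-5-methoxyphenyl}-3-(hydroxymethyl)butanoic acid | COc1cc([C@@H](OCOC5)[C@H]5c2cc(C[C@@H](CC(=O)O)CO)cc(OC)c2OCc2ccccc2)ccc1OCc1ccccc1 | intermediate (not isolated)
17 | (4S)-4-{4-(benzyloxy)-3-[(4S,5S)-4-Ar-1,3-dioxan-5-yl]-5-methoxybenzyl}dihydrofuran-2(3H)-one | COc1cc([C@@H](OCOC5)[C@H]5c2cc(C[C@@H]3COC(=O)C3)cc(OC)c2OCc2ccccc2)ccc1OCc1ccccc1 | intermediate
18 | 2-{(4R,5R)-4-[4-(benzyloxy)-3-methoxyphenyl]-1,3-dioxan-5-yl}-4-bromo-6-methoxyphenol | COc1cc([C@H](OCOC5)[C@@H]5c2cc(Br)cc(OC)c2O)ccc1OCc1ccccc1 | intermediate (not isolated)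
19 | (4R,5R)-4-[4-(benzyloxy)-3-methoxyphenyl]-5-[2-(benzyloxy)-5-bromo-3-methoxyphenyl]-1,3-dioxane | COc1cc([C@H](OCOC5)[C@@H]5c2cc(Br)cc(OC)c2OCc2ccccc2)ccc1OCc1ccccc1 | intermediate
20 | 1-{[(1R,2R)-1-Ar-2-[2-(benzyloxy)-5-bromo-3-methoxyphenyl]-3-(trimethylsilyloxy)propoxy]methyl}-2-(pyridin-2-yl)pyridinium triflate | COc1cc([C@H](OC[n+]3ccccc3-c3ccccn3)[C@@H](CO[Si](C)(C)C)c2cc(Br)cc(OC)c2OCc2ccccc2)ccc1OCc1ccccc1.[O-]S(=O)(=O)C(F)(F)F | intermediate (not isolated)
21 | (1R,2R)-1-[4-(benzyloxy)-3-methoxyphenyl]-2-[2-(benzyloxy)-5-bromo-3-methoxyphenyl]propane-1,3-diol | COc1cc([C@H](O)[C@@H](CO)c2cc(Br)cc(OC)c2OCc2ccccc2)ccc1OCc1ccccc1 | intermediate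
22 | (1R,2R)-1-[4-(benzyloxy)-3-methoxyphenyl]-2-[2-(benzyloxy)-5-bromo-3-methoxyphenyl]-3-[(tert-butyldimethylsilyl)oxy]propan-1-ol | COc1cc([C@H](O)[C@@H](CO[Si](C)(C)C(C)(C)C)c2cc(Br)cc(OC)c2OCc2ccccc2)ccc1OCc1ccccc1 | intermediate
23 | (1S,2R)-1-[4-(benzyloxy)-3-methoxyphenyl]-2-[2-(benzyloxy)-5-bromo-3-methoxyphenyl]-3-[(tert-butyldimethylsilyl)oxy]propyl 4-nitrobenzoate | COc1cc([C@@H](OC(=O)c3ccc(cc3)[N+](=O)[O-])[C@@H](CO[Si](C)(C)C(C)(C)C)c2cc(Br)cc(OC)c2OCc2ccccc2)ccc1OCc1ccccc1 | intermediate (not isolated)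
24 | (1S,2R)-1-[4-(benzyloxy)-3-methoxyphenyl]-2-[2-(benzyloxy)-5-bromo-3-methoxyphenyl]-3-[(tert-butyldimethylsilyl)oxy]propan-1-ol | COc1cc([C@@H](O)[C@@H](CO[Si](C)(C)C(C)(C)C)c2cc(Br)cc(OC)c2OCc2ccccc2)ccc1OCc1ccccc1 | intermediate
25 | (1S,2R)-1-[4-(benzyloxy)-3-methoxyphenyl]-2-[2-(benzyloxy)-5-bromo-3-methoxyphenyl]propane-1,3-diol bis(tert-butyldimethylsilyl) ether | COc1cc([C@@H](O[Si](C)(C)C(C)(C)C)[C@@H](CO[Si](C)(C)C(C)(C)C)c2cc(Br)cc(OC)c2OCc2ccccc2)ccc1OCc1ccccc1 | intermediate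
26 | aryllithium from 25 (lithium in place of bromine) | COc1cc([C@@H](O[Si](C)(C)C(C)(C)C)[C@@H](CO[Si](C)(C)C(C)(C)C)c2cc([Li])cc(OC)c2OCc2ccccc2)ccc1OCc1ccccc1 | intermediate (not isolated)
27 | 4-(benzyloxy)-3-[(1S,2R)-1-Ar-1,3-bis(TBS-oxy)propan-2-yl]-5-methoxybenzaldehyde | COc1cc([C@@H](O[Si](C)(C)C(C)(C)C)[C@@H](CO[Si](C)(C)C(C)(C)C)c2cc(C=O)cc(OC)c2OCc2ccccc2)ccc1OCc1ccccc1 | intermediate (not isolated)
28 | {4-(benzyloxy)-3-[(1S,2R)-1-Ar-1,3-bis(TBS-oxy)propan-2-yl]-5-methoxyphenyl}methanol | COc1cc([C@@H](O[Si](C)(C)C(C)(C)C)[C@@H](CO[Si](C)(C)C(C)(C)C)c2cc(CO)cc(OC)c2OCc2ccccc2)ccc1OCc1ccccc1 | intermediate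
29 | 4-(benzyloxy)-3-[(1S,2R)-1-Ar-1,3-bis(TBS-oxy)propan-2-yl]-5-methoxybenzyl bromide | COc1cc([C@@H](O[Si](C)(C)C(C)(C)C)[C@@H](CO[Si](C)(C)C(C)(C)C)c2cc(CBr)cc(OC)c2OCc2ccccc2)ccc1OCc1ccccc1 | intermediate
30 | lithium enolate of lactone 17 | COc1cc([C@@H](OCOC5)[C@H]5c2cc(C[C@@H]3COC(O[Li])=C3)cc(OC)c2OCc2ccccc2)ccc1OCc1ccccc1 | intermediate (not isolated)
31 | (3S,4S)-3-{4-(benzyloxy)-3-[(1S,2R)-1-Ar-1,3-bis(TBS-oxy)propan-2-yl]-5-methoxybenzyl}-4-{4-(benzyloxy)-3-[(4S,5S)-4-Ar-1,3-dioxan-5-yl]-5-methoxybenzyl}dihydrofuran-2(3H)-one | COc1cc([C@@H](OCOC5)[C@H]5c2cc(C[C@@H]3COC(=O)[C@H]3Cc3cc(OC)c(OCc6ccccc6)c([C@H](CO[Si](C)(C)C(C)(C)C)[C@H](O[Si](C)(C)C(C)(C)C)c4ccc(OCc6ccccc6)c(OC)c4)c3)cc(OC)c2OCc2ccccc2)ccc1OCc1ccccc1 | intermediate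
32 | bipyridinium triflate from 31: on the C4 benzyl arm C1 carries OCH2–(2,2′-bipyridin-1-ium) and C3 carries OSiMe3, configuration (1S,2S) | COc1cc([C@@H](OC[n+]7ccccc7-c7ccccn7)[C@H](CO[Si](C)(C)C)c2cc(C[C@@H]3COC(=O)[C@H]3Cc3cc(OC)c(OCc6ccccc6)c([C@H](CO[Si](C)(C)C(C)(C)C)[C@H](O[Si](C)(C)C(C)(C)C)c4ccc(OCc6ccccc6)c(OC)c4)c3)cc(OC)c2OCc2ccccc2)ccc1OCc1ccccc1.[O-]S(=O)(=O)C(F)(F)F | intermediate (not isolated)
33 | (3S,4S)-3-{4-(benzyloxy)-3-[(1S,2R)-1-Ar-1,3-bis(TBS-oxy)propan-2-yl]-5-methoxybenzyl}-4-{4-(benzyloxy)-3-[(1S,2S)-1-Ar-1,3-dihydroxypropan-2-yl]-5-methoxybenzyl}dihydrofuran-2(3H)-one | COc1cc([C@@H](O)[C@H](CO)c2cc(C[C@@H]3COC(=O)[C@H]3Cc3cc(OC)c(OCc6ccccc6)c([C@H](CO[Si](C)(C)C(C)(C)C)[C@H](O[Si](C)(C)C(C)(C)C)c4ccc(OCc6ccccc6)c(OC)c4)c3)cc(OC)c2OCc2ccccc2)ccc1OCc1ccccc1 | intermediate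
34 | (3S,4S)-3-{4-(benzyloxy)-3-[(1S,2R)-1-Ar-1,3-dihydroxypropan-2-yl]-5-methoxybenzyl}-4-{4-(benzyloxy)-3-[(1S,2S)-1-Ar-1,3-dihydroxypropan-2-yl]-5-methoxybenzyl}dihydrofuran-2(3H)-one | COc1cc([C@@H](O)[C@H](CO)c2cc(C[C@@H]3COC(=O)[C@H]3Cc3cc(OC)c(OCc6ccccc6)c([C@H](CO)[C@H](O)c4ccc(OCc6ccccc6)c(OC)c4)c3)cc(OC)c2OCc2ccccc2)ccc1OCc1ccccc1 | intermediate
35 | CNP0113972.1, (3S,4S)-3-{3-[(1S,2R)-1,3-dihydroxy-1-(4-hydroxy-3-methoxyphenyl)propan-2-yl]-4-hydroxy-5-methoxybenzyl}-4-{3-[(1S,2S)-1,3-dihydroxy-1-(4-hydroxy-3-methoxyphenyl)propan-2-yl]-4-hydroxy-5-methoxybenzyl}dihydrofuran-2(3H)-one | COc1cc([C@@H](O)[C@H](CO)c2cc(C[C@@H]3COC(=O)[C@H]3Cc3cc(OC)c(O)c([C@H](CO)[C@H](O)c4ccc(O)c(OC)c4)c3)cc(OC)c2O)ccc1O | target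

Total step count: 20. Longest linear sequence: 14 steps (steps 1, 2, 4, 10–20); the other branch (steps 1, 2, 3, 5–9, 17–20) has 12.

Steps most likely to fail

Step 3. The crowded 1,2-diaryl alkene may not be accommodated in the confined acid pocket, which would show as slow turnover, weak discrimination between the alkene faces, or competing hydroxymethylation of the electron-rich ring A. The fallback gives up asymmetric induction in favour of resolution and sets out from 5. The classical Prins dioxane synthesis with a non-confined strong acid (paraformaldehyde, TfOH 5 mol %, CHCl3–1,4-dioxane, rt; known for 1-arylpropenes) should give, under thermodynamic control, the racemic trans-dioxane F1. Preparative chromatography on a chiral stationary phase (supercritical CO2, polysaccharide carbamate column) then separates the enantiomers. The (4S,5S) fraction is 7, where the route is rejoined; the other fraction is 8.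

Step 4. The same lack of turnover or of face discrimination may occur in the mirror-image series, and insufficient optical purity would be carried into the (1S,2R) arm. The fallback builds that arm by auxiliary-controlled aldol chemistry and sets out from 3.
- Benzylation (BnBr, K2CO3, DMF) gives 2-(benzyloxy)-5-bromo-3-methoxybenzaldehyde F2.
- Wittig methoxymethylenation (Ph3P(Cl)CH2OMe, KOtBu, THF) gives the enol ether F3, which aqueous HCl in THF hydrolyses to the arylacetaldehyde F4.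
- Pinnick oxidation (NaClO2, NaH2PO4, 2-methyl-2-butene) gives the arylacetic acid F5.
- Its pivaloyl mixed anhydride acylates lithiated (S)-4-benzyl-2-oxazolidinone to give the imide F6.
- The Evans syn-aldol reaction (Bu2BOTf, i-Pr2NEt, CH2Cl2, −78 → 0 °C) with commercial 4-(benzyloxy)-3-methoxybenzaldehyde should give the syn-aldol adduct F7.
- LiBH4 (THF–MeOH, 0 °C) removes the auxiliary and gives the (1S,2R)-diol F8.
- Silylation of both hydroxyls (TBSOTf, 2,6-lutidine) gives 25, where the route is rejoined; steps 10–14, including the inversion, then fall away.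

Step 13. The electron-rich benzylic alkoxyphosphonium ion may ionise before it is displaced, which would give partial retention at C1, or it may eliminate to the alkene. The fallback replaces substitution by oxidation and reduction and sets out from 22. Dess–Martin periodinane (NaHCO3, CH2Cl2, 0 °C) gives the aryl ketone F9, which is reduced at once with LiBH(s-Bu)3 (THF, −78 °C). Felkin–Anh addition of hydride anti to the C2 aryl group should give the (1S,2R) alcohol 24, where the route is rejoined. The ketone is kept cold and buffered because its C2 centre can epimerise.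

Further compounds
F1 | step 3 | racemic trans-2-{4-[4-(benzyloxy)-3-methoxyphenyl]-1,3-dioxan-5-yl}-4-bromo-6-methoxyphenyl acetate (1:1 mixture of the 4S,5S and 4R,5R forms) | COc1cc([C@@H](OCOC5)[C@H]5c2cc(Br)cc(OC)c2OC(C)=O)ccc1OCc1ccccc1.COc1cc([C@H](OCOC5)[C@@H]5c2cc(Br)cc(OC)c2OC(C)=O)ccc1OCc1ccccc1
F2 | step 4 | 2-(benzyloxy)-5-bromo-3-methoxybenzaldehyde | COc1cc(Br)cc(C=O)c1OCc1ccccc1
F3 | step 4 | 2-(benzyloxy)-5-bromo-1-methoxy-3-(2-methoxyethenyl)benzene (E/Z mixture) | COC=Cc1cc(Br)cc(OC)c1OCc1ccccc1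
F4 | step 4 | 2-[2-(benzyloxy)-5-bromo-3-methoxyphenyl]acetaldehyde | O=CCc1cc(Br)cc(OC)c1OCc1ccccc1
F5 | step 4 | 2-[2-(benzyloxy)-5-bromo-3-methoxyphenyl]acetic acid | OC(=O)Cc1cc(Br)cc(OC)c1OCc1ccccc1
F6 | step 4 | (4S)-4-benzyl-3-{2-[2-(benzyloxy)-5-bromo-3-methoxyphenyl]acetyl}-1,3-oxazolidin-2-one | O=C(Cc1cc(Br)cc(OC)c1OCc1ccccc1)N1[C@@H](Cc2ccccc2)COC1=O
F7 | step 4 | (4S)-4-benzyl-3-{(2S,3S)-3-[4-(benzyloxy)-3-methoxyphenyl]-2-[2-(benzyloxy)-5-bromo-3-methoxyphenyl]-3-hydroxypropanoyl}-1,3-oxazolidin-2-one | O=C(N1[C@@H](Cc2ccccc2)COC1=O)[C@@H](c1cc(Br)cc(OC)c1OCc1ccccc1)[C@H](O)c1ccc(OCc2ccccc2)c(OC)c1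
F8 | step 4 | (1S,2R)-1-[4-(benzyloxy)-3-methoxyphenyl]-2-[2-(benzyloxy)-5-bromo-3-methoxyphenyl]propane-1,3-diol | COc1cc([C@@H](O)[C@@H](CO)c2cc(Br)cc(OC)c2OCc2ccccc2)ccc1OCc1ccccc1
F9 | step 13 | (2R)-1-[4-(benzyloxy)-3-methoxyphenyl]-2-[2-(benzyloxy)-5-bromo-3-methoxyphenyl]-3-[(tert-butyldimethylsilyl)oxy]propan-1-one | COc1cc(C(=O)[C@@H](CO[Si](C)(C)C(C)(C)C)c2cc(Br)cc(OC)c2OCc2ccccc2)ccc1OCc1ccccc1
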